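The readings are simulated on assumed constants, and the scatter is random.

I decide to follow one quantity through these flasks, the reach: the integral over time of k = rate/([substrate][reagent]) from a given moment onward, taken at a fixed charge of free catalyst.

| flask | substrate | reagent | free catalyst | temperature | remark | time |
|---|---|---|---|---|---|---|
| dusk | 0.067 M (in portions, 3) | 0.20 M | 0.14 mM | 10 °C | run made earlier; portions every 2.5 min |  |
| midnight | 0.10 M (in portions, 3) | 0.10 M | 0.14 mM | 10 °C | run made earlier; portions every 2.5 min |  |
| east | 0.10 M (in portions, 3) | 0.200 M | 0.14 mM |  | at 10 °C until 25 min, from then on at 30 °C; the portions of substrate follow each other after 2.5 min, the first at the start | 2.0 h |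
| north-west | 0.10 M (in portions, 3) | 0.200 M | 0.040 mM |  | at 10 °C throughout; the portions of substrate follow each other after 2.5 min, the first at the start | 2.0 h |

- dusk (time / min: target / %): 3.00: 4.9; 8.00: 19.1; 15.0: 35.1; 25.0: 46.8; 30.0: 50.8; 40.0: 57.1
- midnight (time / min: target / %): 3.00: 2.3; 6.00: 7.8; 10.0: 12.9; 15.0: 18.7; 25.0: 24.6; 40.0: 29.8

(each reading ± 1 percentage point)

* the flask that ends with the higher amount of target, in percent of the substrate charged, or "neither" when 2 percentage points or less lies between them (east / north-west / neither)
* final target, as a percentage of the substrate charged, in east
* final target, as a percentage of the substrate charged, in north-west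

- the earlier runs do not show what temperature does; that part of a forecast is a guess
- no earlier run changes the charge of free catalyst; that part of a forecast is a guess

The reach can be read in two independent ways. In the midnight run the charges are equal, so 1/[substrate] grows by exactly this integral, and from 15.0 min to 40.0 min it grows by 1.94 M⁻¹. In the dusk run the same window is read from ln([reagent]/[substrate]) divided by the constant difference of the two, which gives 2.46 M⁻¹. One midnight reading shifted by 1 percentage point moves its figure by 0.203 M⁻¹, and both ends of both runs carry such a shift, so I can convict neither run and take the mean.

That mean makes k over the window 0.0880 M⁻¹ min⁻¹, whereas the same readings just after the feed give 0.167 M⁻¹ min⁻¹. If k decays exponentially, its lifetime is 24.9 min. Putting the window's mean at its midpoint errs by 4.26%, less than the 20.8% between the runs, so I let it stand.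

The reach at a moment is then k there times the lifetime. At 25 min it is 2.42 M⁻¹. I replace the feed by its mean time, 2.5 min, where the reach is 5.98 M⁻¹. With substrate as the limiting reagent, my reckoning puts east near 46.1% at the change of temperature, and near 62.1% at the end with the reach left as it is at 10 °C. Warming is unseen, so my estimate for east lies between these. Scaling the reach by the catalyst charge, a guess of first order, gives north-west 27.2%.

The forecast says east, with east at 60% (52% to 71%) and north-west at 29% (20% to 40%), which is above my figure for north-west. On warming it holds that “Warming speeds reaction and probably death more”.

The simulation gives east, with east at 50.8% and north-west at 25.0%.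

    substrate + reagent + free catalyst → target + free catalyst, rate k1*[substrate]*[reagent]*[free catalyst]/(1 + ([substrate]/sat1)) (0.300 M, k = 35.8 M⁻² s⁻¹, Ea = 43.0 kJ mol⁻¹)
    free catalyst → spent catalyst (k = 6.55 × 10⁻⁴ s⁻¹, Ea = 81.0 kJ mol⁻¹)
    (constants at 10 °C)

East stops at 50.8% mainly because free catalyst turns into spent catalyst: without that conversion east ends at >99.9%, and at 1.00 h free catalyst stands at 0% with substrate still at 49.2%. The warming is a part of this: without the second temperature east ends at 60.8%. From 44.1% target at the change to 50.8% at the end, east uses 0.841 M⁻¹, about a third of the reach 2.42 M⁻¹. The same budget, applied to the neighbour of east with 0.040 M substrate, gives 56.1%, and that flask ends at 58.2%.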